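**Strategy.** The 3,6-dihydro-1,2-dioxine ring (numbered O1–O2–C3–C4=C5–C6) is cut across two opposite bonds, C5–C6 and O2–C3, into a C6–O1–O2 unit and a C3–C4–C5 unit. The key step is a one-flask [3+3] annulation that exploits two features: C6 is a peroxy-orthoester-level carbon, hence a latent methoxy(peroxy)carbenium ion, and C3 is the beta carbon of the acetate arm, hence a Michael acceptor. A silylperoxy orthoester carrying the complete dienyl chain is ionised and captured by the tin-bearing carbon of a (2E,4Z)-5-stannylpentadienoate (C5–C6). Fluoride then frees the peroxide, which closes the ring by conjugate addition (O2–C3) under a chiral ammonium counter-ion.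

Key step: step 9

Assumption: one of the two pseudoenantiomeric cinchona-derived cations is taken to direct the peroxide to the enoate face that gives 3R; the sense of induction is to be established on the first run.

Step 1
Reactants: 1 12-bromododecan-1-ol
Product: 2 2-[(12-bromododecyl)oxy]oxane
Conditions: 3,4-dihydro-2H-pyran, PPTS (cat.), CH2Cl2, rt
Reagents that add atoms: 3,4-dihydro-2H-pyran C1=COCCC1
Why: Acid-catalysed addition of the alcohol to the enol ether (tetrahydropyranylation) masks the hydroxyl group so that the bromide can be turned into a Grignard reagent.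

Step 2
Reactants: 2 2-[(12-bromododecyl)oxy]oxane; 3 (2E,4E)-hexa-2,4-dien-1-yl acetate
Product: 5 2-{[(14E,16E)-octadeca-14,16-dien-1-yl]oxy}oxane, via alkylmagnesium bromide 4 (not isolated)
Conditions: Mg, THF, 40 °C; then 3, Li2CuCl4 (3 mol%), THF, −20 to 0 °C
Reagents that add atoms: none
Why: Copper-catalysed cross-coupling of a primary alkyl Grignard reagent with a primary dienylic acetate should proceed by direct substitution at the CH2–OAc carbon and leave the (E,E)-diene untouched, so both side-chain double bonds come from the sorbyl unit.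

Step 3
Reactants: 5 2-{[(14E,16E)-octadeca-14,16-dien-1-yl]oxy}oxane
Product: 6 (14E,16E)-octadeca-14,16-dien-1-ol
Conditions: PPTS (cat.), MeOH, 45 °C
Reagents that add atoms: none
Why: Acid-catalysed acetal exchange with methanol removes the THP group under conditions too mild to protonate the conjugated diene.

Step 4
Reactants: 6 (14E,16E)-octadeca-14,16-dien-1-ol
Product: 7 (2E,4E)-18-bromooctadeca-2,4-diene
Conditions: CBr4, PPh3, CH2Cl2, 0 °C
Reagents that add atoms: tetrabromomethane BrC(Br)(Br)Br
Why: The Appel reaction converts the primary alcohol into the bromide under neutral conditions that a conjugated diene tolerates.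

Step 5
Reactants: 7 (2E,4E)-18-bromooctadeca-2,4-diene; 8 tetramethyl orthocarbonate
Product: 10 (2E,4E)-19,19,19-trimethoxynonadeca-2,4-diene, via dienylmagnesium bromide 9 (not isolated)
Conditions: Mg, THF, 40 °C; then 8 (3 equiv), toluene, 70 °C; Et3N-buffered work-up
Reagents that add atoms: none
Why: Substitution of one methoxy group of the orthocarbonate by the Grignard reagent (orthoester synthesis, the orthoester-level counterpart of the Bodroux–Chichibabin reaction) installs C6 at the carboxylic acid oxidation level and should stop at the orthoester, which is the weaker electrophile.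

Step 6
Reactants: 10 (2E,4E)-19,19,19-trimethoxynonadeca-2,4-diene
Product: 12 triethyl{[(15E,17E)-1,1-dimethoxynonadeca-15,17-dien-1-yl]peroxy}silane, via hydroperoxy orthoester 11 (not isolated)
Conditions: urea·H2O2 (1.1 equiv), PPTS (cat.), 4 Å MS, CH2Cl2–Et2O, −20 °C; then imidazole, Et3SiCl, −20 to 0 °C
Reagents that add atoms: hydrogen peroxide OO; chlorotriethylsilane CC[Si](CC)(CC)Cl
Why: Acid-catalysed exchange of one alkoxy group of the orthoester for a hydroperoxy group (perhydrolysis, as for ketals and peroxy orthoesters) makes the C6–O1 bond, and immediate O-silylation of the hydroperoxide should give a peroxide that can be handled.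

Step 7
Reactants: 13 prop-2-yn-1-ol
Product: 14 (2Z)-3-(tributylstannyl)prop-2-en-1-ol
Conditions: LiAlH4, THF, 0 °C to rt; then Bu3SnOTf, −78 °C to rt
Reagents that add atoms: tributyltin trifluoromethanesulfonate CCCC[Sn](CCCC)(CCCC)OS(=O)(=O)C(F)(F)F
Why: Hydroxyl-directed trans-hydroalumination places aluminium on C3 cis to the CH2O group in a cyclic alkoxyaluminate, and stannylation with retention should give the Z vinylstannane.

Step 8
Reactants: 14 (2Z)-3-(tributylstannyl)prop-2-en-1-ol; 15 methyl (triphenylphosphoranylidene)acetate
Product: 17 methyl (2E,4Z)-5-(tributylstannyl)penta-2,4-dienoate, via stannyl enal 16 (not isolated)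
Conditions: MnO2 (10 equiv), 15, CH2Cl2, rt, dark
Reagents that add atoms: none
Why: Allylic oxidation with in-situ Wittig trapping (tandem oxidation–Wittig) intercepts the isomerisation-prone Z enal at once, the stabilised ylide giving the new C2=C3 bond E while the Z stannyl alkene is kept.

Step 9
Reactants: 12 triethyl{[(15E,17E)-1,1-dimethoxynonadeca-15,17-dien-1-yl]peroxy}silane; 17 methyl (2E,4Z)-5-(tributylstannyl)penta-2,4-dienoate
Product: 19 methyl 2-[(3R)-6-methoxy-6-[(14E,16E)-octadeca-14,16-dien-1-yl]-3,6-dihydro-1,2-dioxin-3-yl]acetate as the C6 epimer pair, via silylperoxy tetraenoate 18 (not isolated)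
Conditions: 12, 17 (1.5 equiv), 2,6-di-tert-butyl-4-methylpyridine (0.3 equiv), Me3SiOTf (1.1 equiv), CH2Cl2, −78 to −40 °C; then toluene, O-allyl-N-(9-anthracenylmethyl)cinchoninium or -cinchonidinium bromide (20 mol%, the pseudoenantiomer that leads to the 3R series), KHF2 (4 equiv), −60 to −40 °C
Reagents that add atoms: none
Why: Proposed new method: Me3SiOTf should ionise the more basic methoxy group of 12 to the methoxy(triethylsilylperoxy)carbenium ion, which is attacked at the tin-bearing carbon C5 of 17 (beta-stannyl cation, loss of Bu3SnOTf, retention of the Z geometry) to make C5–C6 and give 18; bifluoride then cleaves the O–Si bond and the freed peroxide oxygen O2 adds to C3 of the (2E)-enoate, the enolate being protonated by HF, to make O2–C3. The closest known reactions are the trapping of peroxycarbenium ions from monoperoxyketals by allylsilanes, allylstannanes and silyl enol ethers, the one-flask closure of 1,2-dioxolanes by a silylperoxy group after such a C–C bond formation, ipso substitution of alkenylsilanes and alkenylstannanes by oxocarbenium ions, and base-mediated peroxy-Michael closures onto enoates; new here are the orthoester oxidation level of the cation, an alkenylstannane as its partner and chiral-cation control of the conjugate addition. The 1,2-dioxine ring closes in the 6-exo-trig mode, which is possible only because the stannane delivers the C4=C5 bond with Z geometry. C3 is set by reagent control, the peroxide anion reacting as an ion pair with the appropriate cinchona-derived cation (as in phase-transfer epoxidation of enones, where the same kind of ion pair governs the conjugate addition), so that both C6 antipodes of 18 should close to the 3R ester, whereas C6, formed without control in the C–C bond formation, is left as an epimer pair for step 10. The step needs the cation to choose the stannane over the remote (E,E)-diene, which its double oxygen stabilisation and the excess of stannane should secure, and it needs the peroxide to survive, which low temperature, the hindered pyridine buffer and the weakly basic bifluoride should secure against Criegee-type migration, Kornblum–DeLaMare fragmentation and enolate attack on the O–O bond.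

Step 10
Reactants: 19 methyl 2-[(3R)-6-methoxy-6-[(14E,16E)-octadeca-14,16-dien-1-yl]-3,6-dihydro-1,2-dioxin-3-yl]acetate as the C6 epimer pair
Product: 20 methyl 2-[(3R,6S)-6-methoxy-6-[(14E,16E)-octadeca-14,16-dien-1-yl]-3,6-dihydro-1,2-dioxin-3-yl]acetate (xestin B)
Conditions: CSA (5 mol%), MeOH, 0 °C; chromatography; 6R epimer returned to the same conditions
Reagents that add atoms: methanol CO
Why: Acid-catalysed peroxyketal exchange through the ring-retained cyclic peroxycarbenium ion epimerises C6 only (C3 has no ionisable bond under acid), both epimers can hold the methoxy group pseudoaxial (anomeric effect) and are expected in comparable amounts, so separation of the 6S epimer and recycling of the 6R epimer should funnel the 3R material into 20.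

**Compound list**

1 | 12-bromododecan-1-ol | OCCCCCCCCCCCCBr | starting material
2 | 2-[(12-bromododecyl)oxy]oxane | BrCCCCCCCCCCCCOC1CCCCO1 | intermediate
3 | (2E,4E)-hexa-2,4-dien-1-yl acetate | C/C=C/C=C/COC(C)=O | starting material
4 | [12-(oxan-2-yloxy)dodecyl]magnesium bromide (not isolated) | Br[Mg]CCCCCCCCCCCCOC1CCCCO1 | intermediate
5 | 2-{[(14E,16E)-octadeca-14,16-dien-1-yl]oxy}oxane | C/C=C/C=C/CCCCCCCCCCCCCOC1CCCCO1 | intermediate
6 | (14E,16E)-octadeca-14,16-dien-1-ol | C/C=C/C=C/CCCCCCCCCCCCCO | intermediate
7 | (2E,4E)-18-bromooctadeca-2,4-diene | C/C=C/C=C/CCCCCCCCCCCCCBr | intermediate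
8 | tetramethyl orthocarbonate | COC(OC)(OC)OC | starting material
9 | [(14E,16E)-octadeca-14,16-dien-1-yl]magnesium bromide (not isolated) | C/C=C/C=C/CCCCCCCCCCCCC[Mg]Br | intermediate
10 | (2E,4E)-19,19,19-trimethoxynonadeca-2,4-diene (trimethyl orthoester of (15E,17E)-nonadeca-15,17-dienoic acid) | C/C=C/C=C/CCCCCCCCCCCCCC(OC)(OC)OC | intermediate
11 | (15E,17E)-1-hydroperoxy-1,1-dimethoxynonadeca-15,17-diene (not isolated) | C/C=C/C=C/CCCCCCCCCCCCCC(OC)(OC)OO | intermediate
12 | triethyl{[(15E,17E)-1,1-dimethoxynonadeca-15,17-dien-1-yl]peroxy}silane | C/C=C/C=C/CCCCCCCCCCCCCC(OC)(OC)OO[Si](CC)(CC)CC | intermediate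
13 | prop-2-yn-1-ol | C#CCO | starting material
14 | (2Z)-3-(tributylstannyl)prop-2-en-1-ol | CCCC[Sn](CCCC)(CCCC)/C=C\CO | intermediate
15 | methyl (triphenylphosphoranylidene)acetate | COC(=O)C=P(c1ccccc1)(c1ccccc1)c1ccccc1 | starting material
16 | (2Z)-3-(tributylstannyl)prop-2-enal (not isolated) | CCCC[Sn](CCCC)(CCCC)/C=C\C=O | intermediate
17 | methyl (2E,4Z)-5-(tributylstannyl)penta-2,4-dienoate | CCCC[Sn](CCCC)(CCCC)/C=C\C=C\C(=O)OC | intermediate
18 | methyl (2E,4Z,20E,22E)-6-methoxy-6-[(triethylsilyl)peroxy]tetracosa-2,4,20,22-tetraenoate, racemic at C6 (not isolated) | C/C=C/C=C/CCCCCCCCCCCCCC(OC)(OO[Si](CC)(CC)CC)/C=C\C=C\C(=O)OC | intermediate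
19 | methyl 2-[(3R)-6-methoxy-6-[(14E,16E)-octadeca-14,16-dien-1-yl]-3,6-dihydro-1,2-dioxin-3-yl]acetate, C6 epimer pair | C/C=C/C=C/CCCCCCCCCCCCCC1(OC)C=C[C@@H](CC(=O)OC)OO1 | intermediate
20 | methyl 2-[(3R,6S)-6-methoxy-6-[(14E,16E)-octadeca-14,16-dien-1-yl]-3,6-dihydro-1,2-dioxin-3-yl]acetate (xestin B) | C/C=C/C=C/CCCCCCCCCCCCC[C@@]1(OC)C=C[C@@H](CC(=O)OC)OO1 | target

**Total step count:** 10. **Longest linear sequence:** 8 (steps 1–6, 9, 10); steps 7–8 build the stannane in parallel.

**Steps most likely to fail**

1. Step 9 (bears the label). Two processes may go wrong: (a) the ipso attack of the electron-poor dienylstannane on the doubly oxygen-stabilised cation may be too slow, so that Criegee-type O–O heterolysis, protodestannylation or capture of the cation by the chain diene takes over; (b) the ion-paired conjugate addition may not discriminate the enoate faces. The fallback uses known chemistry, sets out from bromide 7 (through its Grignard reagent 9) and stannane 17, and returns at 19. Carboxylation of 9 with CO2 should give (15E,17E)-nonadeca-15,17-dienoic acid F1, which oxalyl chloride converts into (15E,17E)-nonadeca-15,17-dienoyl chloride F2. Stille acylation of 17 with F2 (Pd2(dba)3, P(2-furyl)3, THF) makes the C5–C6 bond before any peroxide is present and should give methyl (2E,4Z,20E,22E)-6-oxotetracosa-2,4,20,22-tetraenoate F3. Perhydrolysis in methanol (urea·H2O2, Sc(OTf)3 cat.) should give methyl (2E,4Z,20E,22E)-6-hydroperoxy-6-methoxytetracosa-2,4,20,22-tetraenoate F4. Et2NH in CF3CH2OH then closes the ring by peroxy-Michael addition to racemic methyl 2-[6-methoxy-6-[(14E,16E)-octadeca-14,16-dien-1-yl]-3,6-dihydro-1,2-dioxin-3-yl]acetate F5. Kinetic resolution with a lipase (Candida antarctica lipase B, pH 7 buffer–MTBE, enzyme chosen by screening to hydrolyse the 3S esters) should remove the 3S series as 2-[(3S)-6-methoxy-6-[(14E,16E)-octadeca-14,16-dien-1-yl]-3,6-dihydro-1,2-dioxin-3-yl]acetic acid F6 and leave the 3R esters, which are 19.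

2. Step 6. The free hydroperoxy orthoester 11 may over-exchange to a bis(peroxy) compound or collapse by loss of methanol before it is silylated, and the resulting oxidant could attack the diene. The fallback sets out from 10 and returns at 19. The peroxide is transferred as an already silylated unit: bis(trimethylsilyl) peroxide with catalytic Me3SiOTf at −78 °C (silyl-transfer acetal exchange) should give {[(15E,17E)-1,1-dimethoxynonadeca-15,17-dien-1-yl]peroxy}trimethylsilane F7 without a free hydroperoxide ever being present. F7 is taken crude into step 9 in place of 12.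

3. Step 10. The equilibrium may lie on the side of the 6R epimer, or prolonged acid may open the ring, so that recycling becomes wasteful. The fallback sets out from 19 and returns at 20, and sets C6 by alkylation at oxygen instead of substitution at carbon. Mild aqueous acid (PPTS, acetone–water) should give the hemiketal methyl 2-[(3R)-6-hydroxy-6-[(14E,16E)-octadeca-14,16-dien-1-yl]-3,6-dihydro-1,2-dioxin-3-yl]acetate F8. F8 is O-methylated at −40 °C with MeOTf and 2,6-di-tert-butyl-4-methylpyridine. The more accessible pseudoequatorial hydroxyl anomer, which has the hydroxyl group and the C3 side chain on opposite faces, should react faster and give 20 under kinetic control.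

**Further compounds**

F1 | step 9 | (15E,17E)-nonadeca-15,17-dienoic acid | C/C=C/C=C/CCCCCCCCCCCCCC(=O)O
F2 | step 9 | (15E,17E)-nonadeca-15,17-dienoyl chloride | C/C=C/C=C/CCCCCCCCCCCCCC(=O)Cl
F3 | step 9 | methyl (2E,4Z,20E,22E)-6-oxotetracosa-2,4,20,22-tetraenoate | C/C=C/C=C/CCCCCCCCCCCCCC(=O)/C=C\C=C\C(=O)OC
F4 | step 9 | methyl (2E,4Z,20E,22E)-6-hydroperoxy-6-methoxytetracosa-2,4,20,22-tetraenoate (racemic) | C/C=C/C=C/CCCCCCCCCCCCCC(OC)(OO)/C=C\C=C\C(=O)OC
F5 | step 9 | methyl 2-[6-methoxy-6-[(14E,16E)-octadeca-14,16-dien-1-yl]-3,6-dihydro-1,2-dioxin-3-yl]acetate (racemic, C6 epimer pair) | C/C=C/C=C/CCCCCCCCCCCCCC1(OC)C=CC(CC(=O)OC)OO1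
F6 | step 9 | 2-[(3S)-6-methoxy-6-[(14E,16E)-octadeca-14,16-dien-1-yl]-3,6-dihydro-1,2-dioxin-3-yl]acetic acid (C6 epimer pair) | C/C=C/C=C/CCCCCCCCCCCCCC1(OC)C=C[C@H](CC(=O)O)OO1
F7 | step 6 | {[(15E,17E)-1,1-dimethoxynonadeca-15,17-dien-1-yl]peroxy}trimethylsilane | C/C=C/C=C/CCCCCCCCCCCCCC(OC)(OC)OO[Si](C)(C)C
F8 | step 10 | methyl 2-[(3R)-6-hydroxy-6-[(14E,16E)-octadeca-14,16-dien-1-yl]-3,6-dihydro-1,2-dioxin-3-yl]acetate (hemiketal, C6 anomer pair) | C/C=C/C=C/CCCCCCCCCCCCCC1(O)C=C[C@@H](CC(=O)OC)OO1
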